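**Retrosynthetic overview**

1. Target 43 ← allyl compound 41 by cross-metathesis (C2′=C3′). The C11 aldehyde comes from a tert-butyl ester, the C3 chloride from a C3 alcohol by radical deoxychlorination under the shield of an axial 1α-silyloxy group, and the 1α-hydroxyl from a C1 ketone.
2. Ring B (closed last) ← aldol condensation of the C8 acetate arm onto a C7 aldehyde (C7=C8), with C9 equilibrated to the equatorial ester.
3. Structural feature: the array C1(O)–C10(quaternary, methyl)–C9–C8(CO2Me), a C1 ketone and the C12 ester in a 1,5-relationship, is the retro-aldol product of a cyclobutanol with a temporary C1–C8 bond. Ring A and that cyclobutane ← one intramolecular [2+2] photocycloaddition of a 6-alkyl dioxinone onto the C10=C9 enoate (bonds C1–C10 and C8–C9).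
4. Photo precursor 20 ← vinylogous aldol of the dioxinone dienolate with a C3 aldehyde (forms C2–C3 and delivers the C3 oxygen handle) and Horner–Wadsworth–Emmons olefination of a C10 methyl ketone.
5. C4/C5 ← δ-lactone template: rhodium-catalysed asymmetric conjugate addition to 5,6-dihydro-2H-pyran-2-one, then two trans-selective enolate alkylations. Ring order: ring A with the cyclobutane (step 11), cyclobutane opened (step 12), ring B (step 17).

Key step: step 11

Remark: locants are those of the target (decalin C1–C10, C11 on C9, C12 the ester carbon on C8, C1′/C2′ the first carbons of the C4 side chain, C10 methyl β); the C3 carbinol is drawn as the expected 3β epimer and C9 of compounds 21–27 as it is expected to leave the cycloaddition, and these two centres are erased (step 20) or equilibrated (step 17) later.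

**Route**

Step 1
Reactants: 1 5,6-dihydro-2H-pyran-2-one; 2 potassium trifluoro(prop-1-en-2-yl)borate
Product: 3 (S)-4-(prop-1-en-2-yl)oxan-2-one
Conditions: [Rh(cod)2]BF4 (3 mol%), (S)-BINAP, Et3N, toluene/H2O, 60 °C
Reagents that add atoms: none
Why: Rhodium-catalysed asymmetric 1,4-addition of an alkenylboron reagent (Hayashi–Miyaura reaction) to the unsaturated δ-lactone; the chiral rhodium–BINAP complex selects the enone face and sets C5, and the ligand enantiomer that gives (S)-3 is chosen by analogy with cyclic enones.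

Step 2
Reactants: 3 (S)-4-(prop-1-en-2-yl)oxan-2-one; 4 tert-butyl(2-iodoethoxy)diphenylsilane
Product: 6 (3R,4S)-3-[2-(tert-butyldiphenylsilyloxy)ethyl]-4-(prop-1-en-2-yl)oxan-2-one (3,4-trans), via lithium enolate 5 (not isolated)
Conditions: LiN(iPr)2, THF, −78 °C; then 4, DMPU, −78 → −20 °C
Reagents that add atoms: none
Why: Enolate alkylation of a β-substituted δ-lactone, in which the electrophile should enter trans to the isopropenyl group; this centre is planarised again in step 3, so only the regiochemistry matters.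

Step 3
Reactants: 6 (3R,4S)-3-[2-(tert-butyldiphenylsilyloxy)ethyl]-4-(prop-1-en-2-yl)oxan-2-one
Product: 8 (3S,4R)-3-[2-(tert-butyldiphenylsilyloxy)ethyl]-3-methyl-4-(prop-1-en-2-yl)oxan-2-one (methyl trans to isopropenyl), via lithium enolate 7 (not isolated)
Conditions: LiN(iPr)2, THF, −78 °C; then MeI, −78 → 0 °C
Reagents that add atoms: iodomethane, CI
Why: Second enolate alkylation forms the C4 quaternary centre; iodomethane should approach the tetrasubstituted enolate anti to the neighbouring isopropenyl group (held pseudo-axial by allylic strain), so the methyl ends trans and the silyloxyethyl arm cis to it, as the target requires.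

Step 4
Reactants: 8 quaternary lactone
Product: 9 (2S,3R)-2-[2-(tert-butyldiphenylsilyloxy)ethyl]-2-methyl-3-(prop-1-en-2-yl)pentane-1,5-diol
Conditions: LiAlH4, THF, 0 °C; aqueous work-up
Reagents that add atoms: none
Why: Hydride reduction of the lactone to the 1,5-diol releases C3 (neopentyl CH2OH) and C7 (CH2OH) without touching the stereocentres.

Step 5
Reactants: 9 diol
Product: 10 diol 9 with the C7 hydroxyl as triethylsilyl ether and the neopentyl C3 hydroxyl free
Conditions: Et3SiCl (1.05 equiv), imidazole, CH2Cl2, −78 °C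
Reagents that add atoms: chlorotriethylsilane, CC[Si](Cl)(CC)CC
Why: Sterically controlled monosilylation, since the unhindered primary C7 alcohol should react much faster than the neopentyl C3 alcohol next to the quaternary carbon.

Step 6
Reactants: 10 mono-silyl ether
Product: 11 α-quaternary C3 aldehyde
Conditions: Dess–Martin periodinane, pyridine, CH2Cl2, 0 °C → rt
Reagents that add atoms: none
Why: Dess–Martin oxidation of the remaining primary alcohol gives an aldehyde that cannot epimerise because C4 is quaternary.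

Step 7
Reactants: 11 C3 aldehyde; 12 2,2,6-trimethyl-4H-1,3-dioxin-4-one
Product: 14 aldol adduct, 2,2-dimethyl-1,3-dioxin-4-one carrying at C6 the chain C2H2–C3H(OH)–C4–C5 (C3 carbinol S, 3β), via lithium dienolate 13 (not isolated)
Conditions: 12, LiN(iPr)2, THF, −78 °C; then 11, −78 °C; aq. NH4Cl
Reagents that add atoms: none
Why: Vinylogous aldol addition of the dioxinone dienolate through its γ-carbon makes the C2–C3 bond without an SN2 reaction at a neopentyl carbon and puts the oxygen handle on C3; Felkin–Anh attack anti to the bulky C5 branch and past the methyl group should favour the 3β carbinol, a centre that is erased in step 20, so a minor epimer converges.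

Step 8
Reactants: 14 aldol adduct
Product: 15 C3 triethylsilyl ether of 14
Conditions: Et3SiOTf, 2,6-lutidine, CH2Cl2, −78 °C
Reagents that add atoms: triethylsilyl trifluoromethanesulfonate, CC[Si](CC)(CC)OS(=O)(=O)C(F)(F)F
Why: Silyl triflate silylation of the hindered secondary alcohol prevents hemiketal formation with the C10 ketone of step 9 and retro-aldol or translactonisation later.

Step 9
Reactants: 15 bis-triethylsilyl ether
Product: 17 C10 methyl ketone, via vicinal diol 16 (not isolated)
Conditions: OsO4 (2 mol%), NaIO4, 2,6-lutidine, dioxane/H2O, rt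
Reagents that add atoms: osmium tetroxide, O=[Os](=O)(=O)=O (transfers the oxygen; regenerated by sodium periodate, [Na+].[O-]I(=O)(=O)=O)
Why: Lemieux–Johnson oxidation, in which OsO4 should dihydroxylate the electron-rich 1,1-disubstituted alkene in preference to the electron-poor dioxinone double bond and periodate cleaves the diol to the methyl ketone.

Step 10
Reactants: 17 methyl ketone; 18 tert-butyl diethylphosphonoacetate
Product: 20 photo precursor, dioxinone tethered through C2–C5 to the (E)-C10=C9 tert-butyl enoate, via sodium phosphonate 19 (not isolated)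
Conditions: 18, NaH, THF, 0 °C; then 17, 0 → 50 °C
Reagents that add atoms: none
Why: Horner–Wadsworth–Emmons olefination of the methyl ketone should give mainly the E enoate (ester anti to the branched C5); the geometry is not critical because C9 becomes a radical centre in step 11 and is equilibrated in step 17, and the weakly basic phosphonate anion should leave the hindered C5–H alone.

Step 11
Reactants: 20 photo precursor
Product: 21 cyclobutane photoadduct (ring A cis-fused to the cyclobutane C1–C8–C9–C10, dioxanone cis-fused on the opposite face, C10 methyl trans to H5)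
Conditions: hν (300 nm lamps, Pyrex), MeCN/acetone 9:1, 0 °C, 3 mM, degassed
Reagents that add atoms: none
Why: Excitation of the dioxinone enone chromophore gives its triplet, whose β-carbon C1 adds to C10 of the tethered enoate to give a 1,4-biradical at C8 and C9, both carbonyl-stabilised, which closes the C8–C9 bond after intersystem crossing. The closest known reaction type is the intramolecular dioxinone–alkene [2+2] photocycloaddition with a four-atom tether, the first half of a de Mayo sequence. Ring A closes by 6-exo-trig attack of C1 on C10 through a chair-like transition state, and the cyclobutane closes by collapse of the 1,4-biradical, necessarily cis-fused to ring A and to the dioxanone, which fixes C1 and C8. C10 is controlled by the C4 and C5 centres: with the C6 arm equatorial and H5 near the alkene plane, the ester-bearing C9 terminus should take the pseudo-equatorial exo position and the smaller methyl the pseudo-axial one, so the methyl ends trans to H5. C9 results from the biradical closure and is not needed, since it is reset in step 17. The step needs straight rather than crossed regiochemistry, which the four-atom tether secures, facial selectivity at C10, which rests on the conformational argument above, and chemoselectivity, which is secured because the side chain carries no alkene at this stage.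

Step 12
Reactants: 21 photoadduct
Product: 23 ring A ketone with the C10 arm C9H(CO2tBu)–C8H2–CO2Me, via cyclobutanol ester 22 (not isolated)
Conditions: K2CO3 (0.3 equiv), MeOH, 0 °C
Reagents that add atoms: methanol, CO
Why: Methoxide opens the dioxanone at its carbonyl, acetone is lost, and the strained cyclobutanol alkoxide undergoes retro-aldol cleavage of the temporary C1–C8 bond (second half of the de Mayo reaction), which gives the C1 ketone and the C8 methyl ester arm; the mild, cold base should spare the β-silyloxy ketone.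

Step 13
Reactants: 23 keto diester
Product: 24 1α-alcohol (axial)
Conditions: LiBH(s-Bu)3 (L-Selectride), THF, −78 °C; AcOH quench at −78 °C
Reagents that add atoms: none
Why: The bulky hydride should attack the cyclohexanone equatorially, as with 4,4-disubstituted 3-ketones, and so gives the axial 1α-alcohol; the cold acidic quench avoids lactonisation of the alkoxide onto the C12 ester.

Step 14
Reactants: 24 1α-alcohol
Product: 25 1α-tert-butyldimethylsilyl ether
Conditions: tBuMe2SiOTf, 2,6-lutidine, CH2Cl2, −78 → 0 °C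
Reagents that add atoms: tert-butyldimethylsilyl trifluoromethanesulfonate, CC(C)(C)[Si](C)(C)OS(=O)(=O)C(F)(F)F
Why: Silyl triflate silylation of the hindered axial alcohol blocks lactonisation during step 17 and installs the axial group that should shield the α face in step 20.

Step 15
Reactants: 25 tetrasilyl ether
Product: 26 C7 primary alcohol
Conditions: PPTS (cat.), MeOH/CH2Cl2, 0 °C
Reagents that add atoms: none
Why: Acid-catalysed methanolysis removes the primary triethylsilyl ether far faster than the hindered secondary triethylsilyl, the tert-butyldimethylsilyl and the tert-butyldiphenylsilyl ethers.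

Step 16
Reactants: 26 C7 alcohol
Product: 27 C7 aldehyde
Conditions: Dess–Martin periodinane, pyridine, CH2Cl2, 0 °C → rt
Reagents that add atoms: none
Why: Dess–Martin oxidation gives the aldehyde under non-basic conditions, and all other hydroxyls are protected.

Step 17
Reactants: 27 aldehyde diester
Product: 29 trans-decalin with C7=C8–CO2Me and the 9β (equatorial) tert-butyl ester, via β-hydroxy ester 28 (not isolated)
Conditions: NaOMe (0.5 equiv), MeOH, 0 → 50 °C
Reagents that add atoms: none
Why: Intramolecular aldol condensation, in which the succinate-type C8 ester enolate (as in a Stobbe condensation) adds to the C7 aldehyde to close ring B (six-membered) and E1cB dehydration to the conjugated ester makes the sequence irreversible; C9 should equilibrate through the dienolate to the 9β ester because the 9α epimer suffers a syn-diaxial clash with the 1α-silyloxy group.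

Step 18
Reactants: 29 decalin
Product: 30 3β-alcohol
Conditions: HF·pyridine, pyridine, THF, 0 °C → rt
Reagents that add atoms: none
Why: Buffered HF cleaves the secondary triethylsilyl ether selectively in the presence of the hindered tert-butyldimethylsilyl and the tert-butyldiphenylsilyl ethers.

Step 19
Reactants: 30 3β-alcohol
Product: 32 cesium oxalate of the C3 alcohol, via methyl oxalate 31 (not isolated)
Conditions: ClC(O)CO2Me, Et3N, DMAP (cat.), CH2Cl2, 0 °C; then CsOH (1.0 equiv), THF/H2O, rt
Reagents that add atoms: methyl chlorooxoacetate, COC(=O)C(Cl)=O; cesium hydroxide, [Cs+].[OH-]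
Why: Acylation of the alcohol and saponification of the very electrophilic oxalate methyl ester with one equivalent of hydroxide, which should leave the conjugated methyl ester and the tert-butyl ester untouched.

Step 20
Reactants: 32 cesium oxalate
Product: 33 3β-chloride (equatorial)
Conditions: Ir[dF(CF3)ppy]2(dtbbpy)PF6 (1 mol%), Cl3CCO2Et, DME/DMF, blue LEDs (450 nm), rt
Reagents that add atoms: ethyl trichloroacetate, CCOC(=O)C(Cl)(Cl)Cl
Why: Photoredox deoxychlorination of a cesium oxalate, in which oxidation by the excited iridium complex and loss of two CO2 give the C3 radical that abstracts chlorine from ethyl trichloroacetate, so no SN2 reaction at the neopentyl C3 is needed; axial approach on the α face is blocked by the syn-axial 1α-silyloxy group, so chlorine should arrive from the β face and end equatorial.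

Step 21
Reactants: 33 chloride
Product: 34 C2′ primary alcohol
Conditions: Bu4NF, AcOH, THF, 0 °C → rt
Reagents that add atoms: none
Why: Buffered fluoride should remove the primary tert-butyldiphenylsilyl ether faster than the hindered axial secondary tert-butyldimethylsilyl ether, and the buffer protects C9 and the chloride from base.

Step 22
Reactants: 34 primary alcohol
Product: 35 C2′ aldehyde
Conditions: Dess–Martin periodinane, pyridine, CH2Cl2, 0 °C → rt
Reagents that add atoms: none
Why: Dess–Martin oxidation of the only free hydroxyl.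

Step 23
Reactants: 35 aldehyde
Product: 36 allyl compound (C4–CH2–CH=CH2)
Conditions: Ph3PCH3Br, KOtBu, THF, 0 °C; then 35, −78 → 0 °C
Reagents that add atoms: methyltriphenylphosphonium bromide, C[P+](c1ccccc1)(c1ccccc1)c1ccccc1.[Br-]
Why: Wittig methylenation, in which the aldehyde should react faster than the ylide deprotonates C9 at low temperature; should C9 be disturbed, the step 17 conditions restore the 9β ester at this stage.

Step 24
Reactants: 36 allyl tert-butyl ester
Product: 38 C11 carboxylic acid, via trimethylsilyl ester 37 (not isolated)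
Conditions: Me3SiOTf, 2,6-lutidine, CH2Cl2, 0 °C; then aq. citric acid
Reagents that add atoms: none
Why: Silyl triflate-mediated cleavage of the tert-butyl ester (loss of 2-methylpropene) and hydrolysis of the silyl ester on work-up, conditions that should spare the silyl ether, the methyl ester, the chloride and the alkene.

Step 25
Reactants: 38 acid
Product: 40 C11 aldehyde (9β), via acid chloride 39 (not isolated)
Conditions: (COCl)2, DMF (cat.), CH2Cl2, 0 °C → rt; then LiAlH(OtBu)3, THF, −78 °C
Reagents that add atoms: none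
Why: Reduction of the acid chloride with the hindered alkoxyaluminium hydride stops at the aldehyde and leaves the methyl ester alone; this avoids a free C11 alcohol, which would lactonise onto the C12 ester, and no base is present to epimerise C9.

Step 26
Reactants: 40 silyl ether aldehyde
Product: 41 1α-hydroxy aldehyde
Conditions: HF·pyridine, pyridine, THF, 0 °C → rt
Reagents that add atoms: none
Why: Buffered HF removes the last silyl ether under conditions that should not enolise the aldehyde; the 1α-hydroxyl and the 9β-formyl group are trans, so no lactol can form.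

Step 27
Reactants: 41 allyl hydroxy aldehyde; 42 2-methylbut-3-en-2-ol
Product: 43 target, methyl (E)-configured side-chain compound CNP0167913.1
Conditions: 42 (10 equiv), second-generation Hoveyda–Grubbs catalyst RuCl2(H2IMes)(=CH-C6H4-2-OiPr) (5 mol%), CH2Cl2, 40 °C
Reagents that add atoms: none
Why: Olefin cross-metathesis of the unhindered terminal alkene with the tertiary allylic alcohol, which dimerises slowly, should give the E alkene; the trisubstituted conjugated C7=C8 bond, the aldehyde, the hydroxyls and the chloride are tolerated.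

**Compound list**

1 | 5,6-dihydro-2H-pyran-2-one | O=C1C=CCCO1 | starting material
2 | potassium trifluoro(prop-1-en-2-yl)borate | [K+].C=C(C)[B-](F)(F)F | starting material
3 | (S)-4-(prop-1-en-2-yl)oxan-2-one | O=C1C[C@@H](C(C)=C)CCO1 | intermediate
4 | tert-butyl(2-iodoethoxy)diphenylsilane | ICCO[Si](c1ccccc1)(c1ccccc1)C(C)(C)C | starting material
5 | lithium enolate of 3 | [Li]OC1=C[C@@H](C(C)=C)CCO1 | intermediate
6 | (3R,4S)-3-[2-(tert-butyldiphenylsilyloxy)ethyl]-4-(prop-1-en-2-yl)oxan-2-one | O=C1[C@H](CCO[Si](c2ccccc2)(c2ccccc2)C(C)(C)C)[C@@H](C(C)=C)CCO1 | intermediate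
7 | lithium enolate of 6 | [Li]OC1=C(CCO[Si](c2ccccc2)(c2ccccc2)C(C)(C)C)[C@@H](C(C)=C)CCO1 | intermediate
8 | (3S,4R)-3-[2-(tert-butyldiphenylsilyloxy)ethyl]-3-methyl-4-(prop-1-en-2-yl)oxan-2-one | O=C1[C@@](C)(CCO[Si](c2ccccc2)(c2ccccc2)C(C)(C)C)[C@@H](C(C)=C)CCO1 | intermediate
9 | (2S,3R)-2-[2-(tert-butyldiphenylsilyloxy)ethyl]-2-methyl-3-(prop-1-en-2-yl)pentane-1,5-diol | OC[C@@](C)(CCO[Si](c1ccccc1)(c1ccccc1)C(C)(C)C)[C@@H](C(C)=C)CCO | intermediate
10 | diol 9 with the C7 hydroxyl as triethylsilyl ether (C3 hydroxyl free) | OC[C@@](C)(CCO[Si](c1ccccc1)(c1ccccc1)C(C)(C)C)[C@@H](C(C)=C)CCO[Si](CC)(CC)CC | intermediate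
11 | C3 aldehyde with quaternary C4 (methyl, silyloxyethyl) and C5 (isopropenyl, 2-triethylsilyloxyethyl) | O=C[C@@](C)(CCO[Si](c1ccccc1)(c1ccccc1)C(C)(C)C)[C@@H](C(C)=C)CCO[Si](CC)(CC)CC | intermediate
12 | 2,2,6-trimethyl-4H-1,3-dioxin-4-one | CC1=CC(=O)OC(C)(C)O1 | starting material
13 | lithium dienolate of 12 | [Li]OC1=CC(=C)OC(C)(C)O1 | intermediate
14 | vinylogous aldol adduct, dioxinone–C2H2–C3H(OH)–C4–C5 chain, C3 carbinol S (3β) | CC1(C)OC(=O)C=C(O1)C[C@H](O)[C@@](C)(CCO[Si](c2ccccc2)(c2ccccc2)C(C)(C)C)[C@@H](C(C)=C)CCO[Si](CC)(CC)CC | intermediate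
15 | C3 triethylsilyl ether of 14 | CC1(C)OC(=O)C=C(O1)C[C@H](O[Si](CC)(CC)CC)[C@@](C)(CCO[Si](c2ccccc2)(c2ccccc2)C(C)(C)C)[C@@H](C(C)=C)CCO[Si](CC)(CC)CC | intermediate
16 | vicinal diol from dihydroxylation of the isopropenyl group of 15 (C10 epimers) | CC1(C)OC(=O)C=C(O1)C[C@H](O[Si](CC)(CC)CC)[C@@](C)(CCO[Si](c2ccccc2)(c2ccccc2)C(C)(C)C)[C@@H](C(C)(O)CO)CCO[Si](CC)(CC)CC | intermediate
17 | C10 methyl ketone | CC1(C)OC(=O)C=C(O1)C[C@H](O[Si](CC)(CC)CC)[C@@](C)(CCO[Si](c2ccccc2)(c2ccccc2)C(C)(C)C)[C@@H](C(C)=O)CCO[Si](CC)(CC)CC | intermediate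
18 | tert-butyl diethylphosphonoacetate | CCOP(=O)(CC(=O)OC(C)(C)C)OCC | starting material
19 | sodium salt of 18 | [Na+].CCOP(=O)([CH-]C(=O)OC(C)(C)C)OCC | intermediate
20 | photo precursor, dioxinone tethered through C2–C5 to the (E)-C10=C9 tert-butyl enoate, 3β-triethylsilyloxy | CC1(C)OC(=O)C=C(O1)C[C@H](O[Si](CC)(CC)CC)[C@@](C)(CCO[Si](c2ccccc2)(c2ccccc2)C(C)(C)C)[C@@H](/C(C)=C/C(=O)OC(C)(C)C)CCO[Si](CC)(CC)CC | intermediate
21 | cyclobutane photoadduct containing ring A, C10 methyl trans to H5, dioxanone and ring A on opposite faces of the cyclobutane | CC1(C)OC(=O)[C@H]2[C@@H](C(=O)OC(C)(C)C)[C@]3(C)[C@@H](CCO[Si](CC)(CC)CC)[C@](C)(CCO[Si](c4ccccc4)(c4ccccc4)C(C)(C)C)[C@@H](O[Si](CC)(CC)CC)C[C@]23O1 | intermediate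
22 | cyclobutanol methyl ester formed by methanolysis of 21 | COC(=O)[C@H]1[C@@H](C(=O)OC(C)(C)C)[C@]2(C)[C@@H](CCO[Si](CC)(CC)CC)[C@](C)(CCO[Si](c3ccccc3)(c3ccccc3)C(C)(C)C)[C@@H](O[Si](CC)(CC)CC)C[C@]12O | intermediate
23 | ring A C1 ketone with C10 methyl and the arm C9H(CO2tBu)–CH2CO2Me | COC(=O)C[C@@H](C(=O)OC(C)(C)C)[C@]1(C)[C@@H](CCO[Si](CC)(CC)CC)[C@](C)(CCO[Si](c2ccccc2)(c2ccccc2)C(C)(C)C)[C@@H](O[Si](CC)(CC)CC)CC1=O | intermediate
24 | 1α-alcohol from 23 | COC(=O)C[C@@H](C(=O)OC(C)(C)C)[C@]1(C)[C@@H](CCO[Si](CC)(CC)CC)[C@](C)(CCO[Si](c2ccccc2)(c2ccccc2)C(C)(C)C)[C@@H](O[Si](CC)(CC)CC)C[C@@H]1O | intermediate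
25 | 1α-tert-butyldimethylsilyl ether of 24 | COC(=O)C[C@@H](C(=O)OC(C)(C)C)[C@]1(C)[C@@H](CCO[Si](CC)(CC)CC)[C@](C)(CCO[Si](c2ccccc2)(c2ccccc2)C(C)(C)C)[C@@H](O[Si](CC)(CC)CC)C[C@@H]1O[Si](C)(C)C(C)(C)C | intermediate
26 | C7 primary alcohol | COC(=O)C[C@@H](C(=O)OC(C)(C)C)[C@]1(C)[C@@H](CCO)[C@](C)(CCO[Si](c2ccccc2)(c2ccccc2)C(C)(C)C)[C@@H](O[Si](CC)(CC)CC)C[C@@H]1O[Si](C)(C)C(C)(C)C | intermediate
27 | C7 aldehyde | COC(=O)C[C@@H](C(=O)OC(C)(C)C)[C@]1(C)[C@@H](CC=O)[C@](C)(CCO[Si](c2ccccc2)(c2ccccc2)C(C)(C)C)[C@@H](O[Si](CC)(CC)CC)C[C@@H]1O[Si](C)(C)C(C)(C)C | intermediate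
28 | ring B β-hydroxy ester (C7 carbinol, C7–C9 epimers) | COC(=O)C1C(O)C[C@H]2[C@](C)(CCO[Si](c3ccccc3)(c3ccccc3)C(C)(C)C)[C@@H](O[Si](CC)(CC)CC)C[C@H](O[Si](C)(C)C(C)(C)C)[C@]2(C)C1C(=O)OC(C)(C)C | intermediate
29 | trans-decalin, C7=C8–CO2Me, 9β-CO2tBu, 1α-OTBS, 3β-OTES, 4α-(2-silyloxyethyl), 4β-methyl, 10β-methyl | COC(=O)C1=CC[C@H]2[C@](C)(CCO[Si](c3ccccc3)(c3ccccc3)C(C)(C)C)[C@@H](O[Si](CC)(CC)CC)C[C@H](O[Si](C)(C)C(C)(C)C)[C@]2(C)[C@H]1C(=O)OC(C)(C)C | intermediate
30 | 3β-alcohol | COC(=O)C1=CC[C@H]2[C@](C)(CCO[Si](c3ccccc3)(c3ccccc3)C(C)(C)C)[C@@H](O)C[C@H](O[Si](C)(C)C(C)(C)C)[C@]2(C)[C@H]1C(=O)OC(C)(C)C | intermediate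
31 | C3 methyl oxalate | COC(=O)C1=CC[C@H]2[C@](C)(CCO[Si](c3ccccc3)(c3ccccc3)C(C)(C)C)[C@@H](OC(=O)C(=O)OC)C[C@H](O[Si](C)(C)C(C)(C)C)[C@]2(C)[C@H]1C(=O)OC(C)(C)C | intermediate
32 | C3 cesium oxalate | [Cs+].COC(=O)C1=CC[C@H]2[C@](C)(CCO[Si](c3ccccc3)(c3ccccc3)C(C)(C)C)[C@@H](OC(=O)C(=O)[O-])C[C@H](O[Si](C)(C)C(C)(C)C)[C@]2(C)[C@H]1C(=O)OC(C)(C)C | intermediate
33 | 3β-chloride | COC(=O)C1=CC[C@H]2[C@](C)(CCO[Si](c3ccccc3)(c3ccccc3)C(C)(C)C)[C@@H](Cl)C[C@H](O[Si](C)(C)C(C)(C)C)[C@]2(C)[C@H]1C(=O)OC(C)(C)C | intermediate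
34 | C2′ primary alcohol | COC(=O)C1=CC[C@H]2[C@](C)(CCO)[C@@H](Cl)C[C@H](O[Si](C)(C)C(C)(C)C)[C@]2(C)[C@H]1C(=O)OC(C)(C)C | intermediate
35 | C2′ aldehyde | COC(=O)C1=CC[C@H]2[C@](C)(CC=O)[C@@H](Cl)C[C@H](O[Si](C)(C)C(C)(C)C)[C@]2(C)[C@H]1C(=O)OC(C)(C)C | intermediate
36 | 4α-allyl compound | COC(=O)C1=CC[C@H]2[C@](C)(CC=C)[C@@H](Cl)C[C@H](O[Si](C)(C)C(C)(C)C)[C@]2(C)[C@H]1C(=O)OC(C)(C)C | intermediate
37 | C11 trimethylsilyl ester | COC(=O)C1=CC[C@H]2[C@](C)(CC=C)[C@@H](Cl)C[C@H](O[Si](C)(C)C(C)(C)C)[C@]2(C)[C@H]1C(=O)O[Si](C)(C)C | intermediate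
38 | C11 carboxylic acid | COC(=O)C1=CC[C@H]2[C@](C)(CC=C)[C@@H](Cl)C[C@H](O[Si](C)(C)C(C)(C)C)[C@]2(C)[C@H]1C(=O)O | intermediate
39 | C11 acid chloride | COC(=O)C1=CC[C@H]2[C@](C)(CC=C)[C@@H](Cl)C[C@H](O[Si](C)(C)C(C)(C)C)[C@]2(C)[C@H]1C(Cl)=O | intermediate
40 | 9β-aldehyde, 1α-silyl ether | COC(=O)C1=CC[C@H]2[C@](C)(CC=C)[C@@H](Cl)C[C@H](O[Si](C)(C)C(C)(C)C)[C@]2(C)[C@H]1C=O | intermediate
41 | 1α-hydroxy 9β-aldehyde with 4α-allyl group | COC(=O)C1=CC[C@H]2[C@](C)(CC=C)[C@@H](Cl)C[C@H](O)[C@]2(C)[C@H]1C=O | intermediate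
42 | 2-methylbut-3-en-2-ol | C=CC(C)(C)O | starting material
43 | CNP0167913.1 | COC(=O)C1=CC[C@H]2[C@](C)(C/C=C/C(C)(C)O)[C@@H](Cl)C[C@H](O)[C@]2(C)[C@H]1C=O | target

**Step count**

Total: 27 steps. Longest linear sequence: 27 steps (1 → 43); all other inputs are commercial.

**Steps most likely to fail**

Step 11. The first bond (C1–C10) may form with poor facial selectivity, because the preference for the methyl over the C9 terminus in the pseudo-axial site is not large for an E enoate, or the biradical may revert instead of closing. Fallback: set out from ketone 17 and condense it with tert-butyl methyl malonate (TiCl4, pyridine, THF; Knoevenagel) to the alkylidene malonate F1. Its ester cis to C5 forces H5 into the alkene plane through 1,3-allylic strain, so C1 should reach C10 only from the face that leaves the methyl trans to H5. Irradiation as in step 11 would give the cyclobutane F2 and K2CO3 in methanol the keto triester F3. Krapcho dealkoxycarbonylation of the geminal methyl ester (LiCl, wet DMSO, 130 °C) then comes back to the route at 23, as C9 epimers that converge in step 17.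

Step 20. Chlorine atom transfer to the C3 radical may take place on the α face, or the radical may be reduced by hydrogen abstraction. Fallback: set out from alcohol 30, oxidise it with Dess–Martin periodinane to the C3 ketone F4, and reduce with LiBH(s-Bu)3 by equatorial attack to the axial 3α-alcohol F5. Substitution with inversion (Ph3P, N-chlorosuccinimide, THF; Appel-type) comes back to the route at chloride 33. Elimination toward C2 competes at this neopentyl centre, which is why this ionic path is the reserve and not the first choice.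

Step 17. Enolisation of the aldehyde with self-condensation may outrun the ester aldol, or dehydration may stall at the β-hydroxy ester. Fallback: set out from aldehyde 27 and methylenate it (Ph3P=CH2, THF) to the terminal alkene F6. Kinetic deprotonation of the methyl ester at C8 (LiN(iPr)2, −78 °C) and trapping with dimethyl(methylidene)ammonium iodide give the Mannich base F7; N-methylation (MeI) and elimination (DBU) give the α-methylene ester F8. Ring-closing metathesis (second-generation Hoveyda–Grubbs catalyst, toluene, 80 °C) forms C7=C8 directly to give F9, and equilibration of C9 with NaOMe in methanol comes back to the route at 29.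

Further compounds
F1 | step 11 | alkylidene malonate analogue of 20, C10(Me)=C9(CO2Me)(CO2tBu) | CC1(C)OC(=O)C=C(O1)C[C@H](O[Si](CC)(CC)CC)[C@@](C)(CCO[Si](c2ccccc2)(c2ccccc2)C(C)(C)C)[C@@H](C(C)=C(C(=O)OC)C(=O)OC(C)(C)C)CCO[Si](CC)(CC)CC
F2 | step 11 | cyclobutane photoadduct with geminal diester at C9 | CC1(C)OC(=O)[C@H]2C(C(=O)OC)(C(=O)OC(C)(C)C)[C@]3(C)[C@@H](CCO[Si](CC)(CC)CC)[C@](C)(CCO[Si](c4ccccc4)(c4ccccc4)C(C)(C)C)[C@@H](O[Si](CC)(CC)CC)C[C@]23O1
F3 | step 11 | ring A ketone with the C10 arm C9(CO2Me)(CO2tBu)–CH2CO2Me | COC(=O)CC(C(=O)OC)(C(=O)OC(C)(C)C)[C@]1(C)[C@@H](CCO[Si](CC)(CC)CC)[C@](C)(CCO[Si](c2ccccc2)(c2ccccc2)C(C)(C)C)[C@@H](O[Si](CC)(CC)CC)CC1=O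
F4 | step 20 | C3 ketone from 30 | COC(=O)C1=CC[C@H]2[C@](C)(CCO[Si](c3ccccc3)(c3ccccc3)C(C)(C)C)C(=O)C[C@H](O[Si](C)(C)C(C)(C)C)[C@]2(C)[C@H]1C(=O)OC(C)(C)C
F5 | step 20 | 3α-alcohol (axial), C3 epimer of 30 | COC(=O)C1=CC[C@H]2[C@](C)(CCO[Si](c3ccccc3)(c3ccccc3)C(C)(C)C)[C@H](O)C[C@H](O[Si](C)(C)C(C)(C)C)[C@]2(C)[C@H]1C(=O)OC(C)(C)C
F6 | step 17 | terminal alkene from methylenation of 27 (C5–CH2–CH=CH2) | COC(=O)C[C@@H](C(=O)OC(C)(C)C)[C@]1(C)[C@@H](CC=C)[C@](C)(CCO[Si](c2ccccc2)(c2ccccc2)C(C)(C)C)[C@@H](O[Si](CC)(CC)CC)C[C@@H]1O[Si](C)(C)C(C)(C)C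
F7 | step 17 | Mannich base, C8 carrying CH2NMe2 | COC(=O)C(CN(C)C)[C@@H](C(=O)OC(C)(C)C)[C@]1(C)[C@@H](CC=C)[C@](C)(CCO[Si](c2ccccc2)(c2ccccc2)C(C)(C)C)[C@@H](O[Si](CC)(CC)CC)C[C@@H]1O[Si](C)(C)C(C)(C)C
F8 | step 17 | α-methylene methyl ester at C8 | COC(=O)C(=C)[C@@H](C(=O)OC(C)(C)C)[C@]1(C)[C@@H](CC=C)[C@](C)(CCO[Si](c2ccccc2)(c2ccccc2)C(C)(C)C)[C@@H](O[Si](CC)(CC)CC)C[C@@H]1O[Si](C)(C)C(C)(C)C
F9 | step 17 | ring-closed decalin with 9α-CO2tBu, C9 epimer of 29 | COC(=O)C1=CC[C@H]2[C@](C)(CCO[Si](c3ccccc3)(c3ccccc3)C(C)(C)C)[C@@H](O[Si](CC)(CC)CC)C[C@H](O[Si](C)(C)C(C)(C)C)[C@]2(C)[C@@H]1C(=O)OC(C)(C)C
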